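**Plan**

- Retrosynthesis: the butenolide is opened at O–C16 and C16–C17 (terminal enyne + (Z)-3-iodobut-2-enoic acid). The side chain is then cut at C9–C11 (alkylzinc + C9 enol triflate), ring A at C3–C4 (radical closure), and last the two C10 alkyl bonds (C10–CH3, C10–C1).
- Enabling feature: ring B (C5–C10) with the C8 methyl, the C9 oxygen function and the C5 stereocentre is (R)-carvone atom for atom. The isopropenyl group supplies C4 and one geminal methyl; its =CH2 becomes the other methyl on taking up a hydrogen atom, leaving a tertiary C4 radical beside an acrylate arm on C10.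
- Forward order: ring B is bought as carvone; C10 is quaternised by two alkylations; ring A is closed by the radical 6-endo cyclisation to the trans-decalin. The ester is then excised, C9 becomes an enol triflate, the side chain is joined by Negishi coupling, and the butenolide ring is closed last.
- Stereochemistry: C5 comes from (R)-carvone; C10 from alkylation anti to the isopropenyl group; C13=C14 (E) from a Wittig reaction of a lactone ylide; C15=C16 (Z) from anti addition of the carboxylate across the alkyne.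

Key step: step 3

Assumption: terpenoid numbering is used (decalin C1–C10, tether C11–C12, C13=C14 with C20H2OH on C13, ylidene bond C15=C16, butenolide C16–C19), and the alkyne is carried as its triisopropylsilyl derivative because a trimethylsilyl alkyne would not survive the hydroxide of step 9.

**Route**

Step 1
Reactants: 1 (R)-(−)-carvone
Product: 3 trans-6-methylcarvone, via carvone lithium dienolate 2 (not isolated)
Conditions: LiN(i-Pr)2, THF, −78 °C; MeI, −78 → 0 °C
Reagents that add atoms: iodomethane, CI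
Why: Kinetic α′-deprotonation followed by enolate C-methylation installs the future C10 methyl, and the product can be used as its C6 epimer mixture because step 2 planarises that carbon again.

Step 2
Reactants: 3 trans-6-methylcarvone; 4 methyl 2-(bromomethyl)acrylate
Product: 6 methyl 2-{[(1S,6S)-1,3-dimethyl-2-oxo-6-(prop-1-en-2-yl)cyclohex-3-en-1-yl]methyl}prop-2-enoate, via methylcarvone lithium enolate 5 (not isolated)
Conditions: LiN(i-Pr)2, THF, −78 → 0 °C; then 4, −78 °C → rt
Reagents that add atoms: none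
Why: Enolate alkylation (SN2′ addition–elimination on the allylic bromide) should occur on the face of the tetrasubstituted enolate anti to the neighbouring isopropenyl group, which sets quaternary C10 with the methyl cis and the acrylate arm trans to the future C4.

Step 3
Reactants: 6 methyl 2-{[(1S,6S)-1,3-dimethyl-2-oxo-6-(prop-1-en-2-yl)cyclohex-3-en-1-yl]methyl}prop-2-enoate
Product: 7 methyl (2S,4aS,8aS)-4,4,7,8a-tetramethyl-8-oxo-1,2,3,4,4a,5,8,8a-octahydronaphthalene-2-carboxylate
Conditions: Fe(acac)3 (0.3 equiv), PhSiH3 (2.5 equiv), EtOH/(CH2OH)2 5:1, 60 °C, 0.02 M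
Reagents that add atoms: none
Why: An iron hydride formed from Fe(acac)3 and PhSiH3 transfers a hydrogen atom to the terminal CH2 of the isopropenyl group, which creates the second C4 methyl and a nucleophilic tertiary C4 radical; this adds to the unsubstituted acrylate terminus C3, and the resulting α-ester radical at C2 is reduced by divalent iron to the enolate and protonated by ethanol. The closest known reaction type is the metal-hydride hydrogen-atom-transfer reductive olefin coupling in its intramolecular Giese form. Ring A closes 6-endo-trig through the new C3–C4 bond, because the 5-exo alternative would require attack at the fully substituted, polarity-mismatched α-carbon C2. No ring-fusion centre is created: C5 and C10 are already fixed with C4 and C1 trans-diequatorial on ring B, so a chair transition state can only give the trans-decalin, while the single new stereocentre C2 is set in the final protonation without a strong facial bias (the equatorial, thermodynamic epimer is drawn) and is deleted in step 5. The step needs hydrogen-atom transfer to the electron-neutral 1,1-disubstituted alkene in preference to the acrylate and the enone, and 6-endo regiochemistry; the first is secured by the preference of the metal hydride for the electron-rich alkene and the second by the α-substitution of the acrylate.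

Step 4
Reactants: 7 methyl (2S,4aS,8aS)-4,4,7,8a-tetramethyl-8-oxo-1,2,3,4,4a,5,8,8a-octahydronaphthalene-2-carboxylate
Product: 8 (2S,4aS,8aS)-4,4,7,8a-tetramethyl-8-oxo-1,2,3,4,4a,5,8,8a-octahydronaphthalene-2-carboxylic acid
Conditions: LiOH·H2O, THF/MeOH/H2O, rt; then 1 M HCl to pH 3
Reagents that add atoms: lithium hydroxide, [Li+].[OH-]
Why: Saponification of the unhindered secondary methyl ester is routine, the enone is inert to hydroxide at room temperature, and any epimerisation at C2 is harmless.

Step 5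
Reactants: 8 (2S,4aS,8aS)-4,4,7,8a-tetramethyl-8-oxo-1,2,3,4,4a,5,8,8a-octahydronaphthalene-2-carboxylic acid
Product: 11 (4aS,8aS)-2,5,5,8a-tetramethyl-4a,5,6,7,8,8a-hexahydronaphthalen-1(4H)-one, via acid chloride 9 (not isolated), via Barton ester 10 (not isolated)
Conditions: (COCl)2, cat. DMF, CH2Cl2, 0 °C → rt; then sodium 2-mercaptopyridine N-oxide, cat. DMAP, t-BuSH, PhMe, tungsten lamp, 80 °C
Reagents that add atoms: none
Why: In this Barton reductive decarboxylation the thiohydroxamate ester fragments to CO2 and a secondary C2 radical that takes hydrogen from the thiol, which removes the activating group and the transient C2 centre without touching the enone.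

Step 6
Reactants: 11 (4aS,8aS)-2,5,5,8a-tetramethyl-4a,5,6,7,8,8a-hexahydronaphthalen-1(4H)-one
Product: 13 (4aS,8aS)-2,5,5,8a-tetramethyl-3,4,4a,5,6,7,8,8a-octahydronaphthalen-1-yl trifluoromethanesulfonate, via decalin lithium enolate 12 (not isolated)
Conditions: LiBH(s-Bu)3, THF, −78 °C; then PhNTf2, −78 °C → rt
Reagents that add atoms: N-phenylbis(trifluoromethanesulfonimide), O=S(=O)(N(c1ccccc1)S(=O)(=O)C(F)(F)F)C(F)(F)F
Why: Conjugate hydride reduction of the enone (1,2-attack at C9 is blocked by quaternary C10) gives the C8=C9 enolate regiospecifically, and O-sulfonylation traps it as the tetrasubstituted enol triflate in a reductive enolate-trapping sequence.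

Step 7
Reactants: 14 α-bromo-γ-butyrolactone
Product: 15 (2-oxooxolan-3-yl)triphenylphosphonium bromide
Conditions: PPh3, THF, reflux
Reagents that add atoms: triphenylphosphine, c1ccc(cc1)P(c1ccccc1)c1ccccc1
Why: SN2 quaternisation of triphenylphosphine by the activated α-bromo lactone should give the crystalline phosphonium salt.

Step 8
Reactants: 15 (2-oxooxolan-3-yl)triphenylphosphonium bromide; 16 3-(triisopropylsilyl)prop-2-ynal
Product: 18 (E)-3-[3-(triisopropylsilyl)prop-2-yn-1-ylidene]oxolan-2-one, via lactone ylide 17 (not isolated)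
Conditions: Et3N, CH2Cl2, 0 °C → rt
Reagents that add atoms: none
Why: The Wittig reaction of a carbonyl-stabilised ylide is E-selective, which places the alkynyl group trans to the lactone carbonyl and cis to the ring CH2 and so fixes the C13=C14 geometry of the target.

Step 9
Reactants: 18 (E)-3-[3-(triisopropylsilyl)prop-2-yn-1-ylidene]oxolan-2-one
Product: 20 methyl (E)-2-(2-hydroxyethyl)-5-(triisopropylsilyl)pent-2-en-4-ynoate, via potassium hydroxy carboxylate 19 (not isolated)
Conditions: KOH (1.0 equiv), THF/H2O, 0 °C → rt; evaporate; MeI, DMF, rt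
Reagents that add atoms: potassium hydroxide, [K+].[OH-]; iodomethane, CI
Why: Lactone saponification followed by SN2 O-methylation of the carboxylate salt opens the ring without an acidic stage at which the γ-hydroxy acid would relactonise, and the triisopropylsilyl alkyne tolerates the hydroxide.

Step 10
Reactants: 20 methyl (E)-2-(2-hydroxyethyl)-5-(triisopropylsilyl)pent-2-en-4-ynoate
Product: 21 methyl (E)-2-(2-iodoethyl)-5-(triisopropylsilyl)pent-2-en-4-ynoate
Conditions: PPh3, I2, imidazole, CH2Cl2, 0 °C (crude 20 used directly)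
Reagents that add atoms: iodine, [I][I]
Why: The Appel-type iodination replaces the primary hydroxyl by iodide through SN2 displacement of an alkoxyphosphonium ion under neutral conditions that leave the enynoate geometry intact.

Step 11
Reactants: 21 methyl (E)-2-(2-iodoethyl)-5-(triisopropylsilyl)pent-2-en-4-ynoate; 13 (4aS,8aS)-2,5,5,8a-tetramethyl-3,4,4a,5,6,7,8,8a-octahydronaphthalen-1-yl trifluoromethanesulfonate
Product: 23 methyl (E)-2-{2-[(4aS,8aS)-2,5,5,8a-tetramethyl-3,4,4a,5,6,7,8,8a-octahydronaphthalen-1-yl]ethyl}-5-(triisopropylsilyl)pent-2-en-4-ynoate, via alkylzinc iodide 22 (not isolated)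
Conditions: Zn dust, LiCl, THF, 40 °C; then 13, Pd(OAc)2 (5 mol %), SPhos (10 mol %), THF/NMP, 50 °C
Reagents that add atoms: none
Why: In this Negishi sp2–sp3 coupling zinc inserts into the primary C–I bond of the ester-bearing iodide, and a bulky electron-rich biarylphosphine palladium catalyst should achieve oxidative addition into the hindered enol triflate and reductive elimination faster than β-hydride elimination, forming C9–C11 with both alkene geometries retained.

Step 12
Reactants: 23 methyl (E)-2-{2-[(4aS,8aS)-2,5,5,8a-tetramethyl-3,4,4a,5,6,7,8,8a-octahydronaphthalen-1-yl]ethyl}-5-(triisopropylsilyl)pent-2-en-4-ynoate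
Product: 24 (E)-2-{2-[(4aS,8aS)-2,5,5,8a-tetramethyl-3,4,4a,5,6,7,8,8a-octahydronaphthalen-1-yl]ethyl}-5-(triisopropylsilyl)pent-2-en-4-yn-1-ol
Conditions: i-Bu2AlH (2.5 equiv), CH2Cl2, −78 °C; aq. potassium sodium tartrate
Reagents that add atoms: none
Why: Aluminium hydride 1,2-reduction of the conjugated methyl ester gives the C20 allylic alcohol at low temperature without hydroalumination of the silylated alkyne.

Step 13
Reactants: 24 (E)-2-{2-[(4aS,8aS)-2,5,5,8a-tetramethyl-3,4,4a,5,6,7,8,8a-octahydronaphthalen-1-yl]ethyl}-5-(triisopropylsilyl)pent-2-en-4-yn-1-ol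
Product: 25 (E)-2-{2-[(4aS,8aS)-2,5,5,8a-tetramethyl-3,4,4a,5,6,7,8,8a-octahydronaphthalen-1-yl]ethyl}pent-2-en-4-yn-1-ol
Conditions: Bu4NF, THF, 0 °C → rt
Reagents that add atoms: none
Why: Fluoride-induced protodesilylation of the alkynylsilane frees the terminal alkyne needed for the final coupling.

Step 14
Reactants: 26 but-2-ynoic acid
Product: 27 (Z)-3-iodobut-2-enoic acid
Conditions: NaI, AcOH, 110 °C
Reagents that add atoms: sodium iodide, [Na+].[I-]
Why: Conjugate hydroiodination of the ynoic acid proceeds by anti addition of iodide and a proton, which should give the Z β-iodo acid with iodine cis to the carboxyl group.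

Step 15
Reactants: 25 (E)-2-{2-[(4aS,8aS)-2,5,5,8a-tetramethyl-3,4,4a,5,6,7,8,8a-octahydronaphthalen-1-yl]ethyl}pent-2-en-4-yn-1-ol; 27 (Z)-3-iodobut-2-enoic acid
Product: 29 CNP0288110.2, via enynoic acid 28 (not isolated)
Conditions: PdCl2(PPh3)2 (5 mol %), CuI (10 mol %), Et3N, MeCN, rt, dark
Reagents that add atoms: none
Why: Sonogashira coupling forms C16–C17 with retention of the Z acid geometry, and the cis carboxylate then adds anti across the metal-activated alkyne in a 5-exo-dig lactonisation, which should give the Z γ-ylidene butenolide with the free allylic alcohol untouched.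

**Compound list**

1 | (R)-(−)-carvone | CC1=CC[C@H](CC1=O)C(C)=C | starting material
2 | lithium dienolate of carvone | [Li+].CC1=CC[C@H](C=C1[O-])C(C)=C | intermediate
3 | trans-6-methylcarvone, (5R,6S)-2,6-dimethyl-5-(prop-1-en-2-yl)cyclohex-2-en-1-one (major epimer shown; C6 epimer mixture is used) | CC1=CC[C@@H](C(C)=C)[C@H](C)C1=O | intermediate
4 | methyl 2-(bromomethyl)acrylate | C=C(CBr)C(=O)OC | starting material
5 | lithium enolate of 6-methylcarvone | [Li+].CC1=CC[C@@H](C(C)=C)C(C)=C1[O-] | intermediate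
6 | methyl 2-{[(1S,6S)-1,3-dimethyl-2-oxo-6-(prop-1-en-2-yl)cyclohex-3-en-1-yl]methyl}prop-2-enoate | CC1=CC[C@@H](C(C)=C)[C@](C)(CC(=C)C(=O)OC)C1=O | intermediate
7 | methyl (2S,4aS,8aS)-4,4,7,8a-tetramethyl-8-oxo-1,2,3,4,4a,5,8,8a-octahydronaphthalene-2-carboxylate (equatorial C2 epimer shown; the C2 epimer serves equally) | CC1=CC[C@H]2C(C)(C)C[C@H](C(=O)OC)C[C@]2(C)C1=O | intermediate
8 | (2S,4aS,8aS)-4,4,7,8a-tetramethyl-8-oxo-1,2,3,4,4a,5,8,8a-octahydronaphthalene-2-carboxylic acid | CC1=CC[C@H]2C(C)(C)C[C@H](C(=O)O)C[C@]2(C)C1=O | intermediate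
9 | acid chloride of 8 | CC1=CC[C@H]2C(C)(C)C[C@H](C(=O)Cl)C[C@]2(C)C1=O | intermediate
10 | Barton ester of 8 (2-thioxopyridin-1(2H)-yl ester) | CC1=CC[C@H]2C(C)(C)C[C@H](C(=O)ON3C=CC=CC3=S)C[C@]2(C)C1=O | intermediate
11 | (4aS,8aS)-2,5,5,8a-tetramethyl-4a,5,6,7,8,8a-hexahydronaphthalen-1(4H)-one | CC1=CC[C@H]2C(C)(C)CCC[C@]2(C)C1=O | intermediate
12 | lithium (4aS,8aS)-2,5,5,8a-tetramethyl-3,4,4a,5,6,7,8,8a-octahydronaphthalen-1-olate | [Li+].[O-]C1=C(C)CC[C@H]2C(C)(C)CCC[C@]12C | intermediate
13 | (4aS,8aS)-2,5,5,8a-tetramethyl-3,4,4a,5,6,7,8,8a-octahydronaphthalen-1-yl trifluoromethanesulfonate | FC(F)(F)S(=O)(=O)OC1=C(C)CC[C@H]2C(C)(C)CCC[C@]12C | intermediate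
14 | α-bromo-γ-butyrolactone (racemic) | O=C1OCCC1Br | starting material
15 | (2-oxooxolan-3-yl)triphenylphosphonium bromide | [Br-].O=C1OCCC1[P+](c1ccccc1)(c1ccccc1)c1ccccc1 | intermediate
16 | 3-(triisopropylsilyl)prop-2-ynal | O=CC#C[Si](C(C)C)(C(C)C)C(C)C | starting material
17 | 3-(triphenyl-λ5-phosphanylidene)oxolan-2-one | O=C1OCCC1=P(c1ccccc1)(c1ccccc1)c1ccccc1 | intermediate
18 | (E)-3-[3-(triisopropylsilyl)prop-2-yn-1-ylidene]oxolan-2-one | O=C1OCC/C1=C\C#C[Si](C(C)C)(C(C)C)C(C)C | intermediate
19 | potassium (E)-2-(2-hydroxyethyl)-5-(triisopropylsilyl)pent-2-en-4-ynoate | [K+].[O-]C(=O)/C(CCO)=C/C#C[Si](C(C)C)(C(C)C)C(C)C | intermediate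
20 | methyl (E)-2-(2-hydroxyethyl)-5-(triisopropylsilyl)pent-2-en-4-ynoate | COC(=O)/C(CCO)=C/C#C[Si](C(C)C)(C(C)C)C(C)C | intermediate
21 | methyl (E)-2-(2-iodoethyl)-5-(triisopropylsilyl)pent-2-en-4-ynoate | COC(=O)/C(CCI)=C/C#C[Si](C(C)C)(C(C)C)C(C)C | intermediate
22 | {(E)-3-(methoxycarbonyl)-6-(triisopropylsilyl)hex-3-en-5-yn-1-yl}zinc iodide | COC(=O)/C(CC[Zn]I)=C/C#C[Si](C(C)C)(C(C)C)C(C)C | intermediate
23 | methyl (E)-2-{2-[(4aS,8aS)-2,5,5,8a-tetramethyl-3,4,4a,5,6,7,8,8a-octahydronaphthalen-1-yl]ethyl}-5-(triisopropylsilyl)pent-2-en-4-ynoate | COC(=O)/C(CCC1=C(C)CC[C@H]2C(C)(C)CCC[C@]12C)=C/C#C[Si](C(C)C)(C(C)C)C(C)C | intermediate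
24 | (E)-2-{2-[(4aS,8aS)-2,5,5,8a-tetramethyl-3,4,4a,5,6,7,8,8a-octahydronaphthalen-1-yl]ethyl}-5-(triisopropylsilyl)pent-2-en-4-yn-1-ol | OC/C(CCC1=C(C)CC[C@H]2C(C)(C)CCC[C@]12C)=C/C#C[Si](C(C)C)(C(C)C)C(C)C | intermediate
25 | (E)-2-{2-[(4aS,8aS)-2,5,5,8a-tetramethyl-3,4,4a,5,6,7,8,8a-octahydronaphthalen-1-yl]ethyl}pent-2-en-4-yn-1-ol | OC/C(CCC1=C(C)CC[C@H]2C(C)(C)CCC[C@]12C)=C/C#C | intermediate
26 | but-2-ynoic acid | CC#CC(=O)O | starting material
27 | (Z)-3-iodobut-2-enoic acid | C/C(I)=C/C(=O)O | intermediate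
28 | (2Z,6E)-7-(hydroxymethyl)-3-methyl-9-[(4aS,8aS)-2,5,5,8a-tetramethyl-3,4,4a,5,6,7,8,8a-octahydronaphthalen-1-yl]nona-2,6-dien-4-ynoic acid | OC(=O)/C=C(C)\C#C/C=C(/CO)CCC1=C(C)CC[C@H]2C(C)(C)CCC[C@]12C | intermediate
29 | CNP0288110.2, (5Z)-5-{(2E)-3-(hydroxymethyl)-5-[(4aS,8aS)-2,5,5,8a-tetramethyl-3,4,4a,5,6,7,8,8a-octahydronaphthalen-1-yl]pent-2-en-1-ylidene}-4-methylfuran-2(5H)-one | CC1=CC(=O)O/C1=C\C=C(\CO)CCC1=C(C)CC[C@H]2C(C)(C)CCC[C@]12C | target

**Step count**

Total: 15 steps. Longest linear sequence: 10 steps from (R)-carvone (steps 1–6, 11, 12, 13, 15). Steps 7–10 make the side-chain iodide and step 14 makes the iodo acid.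

**Steps most likely to fail, with fallbacks**

Step 3 (radical ring closure). Hydrogen-atom transfer may go to the acrylate instead of the isopropenyl group. That would give plain reduction of the acceptor or a wrong-way cyclisation started from C2, and the C4 radical may also be reduced before it closes the ring. Fallback: setting out from 6, dry HCl in CH2Cl2 at −20 °C should add in the Markovnikov sense to the isopropenyl group alone. This gives the tertiary chloride methyl 2-{[(1S,6R)-6-(2-chloropropan-2-yl)-1,3-dimethyl-2-oxocyclohex-3-en-1-yl]methyl}prop-2-enoate F1. Slow addition of Bu3SnH with AIBN in toluene at 90 °C then generates the C4 radical by chlorine abstraction at that site only, and the tin-mediated 6-endo Giese cyclisation returns to the route at 7.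

Step 11 (Negishi coupling). Oxidative addition and transmetalation at the tetrasubstituted triflate beside quaternary C10 may be so slow that the alkylzinc is lost to β-hydride elimination or protonation. Fallback: setting out from 13, a Stille coupling with tributyl(vinyl)stannane (Pd(PPh3)4, LiCl, THF, reflux) is an sp2–sp2 coupling that tolerates hindered enol triflates. It gives the diene (4aS,8aS)-1-ethenyl-2,5,5,8a-tetramethyl-3,4,4a,5,6,7,8,8a-octahydronaphthalene F2. 9-BBN followed by NaOH/H2O2 hydroborates only the vinyl group and gives the primary alcohol 2-[(4aS,8aS)-2,5,5,8a-tetramethyl-3,4,4a,5,6,7,8,8a-octahydronaphthalen-1-yl]ethan-1-ol F3. PPh3/I2/imidazole converts it into the iodide (4aS,8aS)-1-(2-iodoethyl)-2,5,5,8a-tetramethyl-3,4,4a,5,6,7,8,8a-octahydronaphthalene F4. The sodium salt of trimethyl phosphonoacetate (NaH, DMF, 60 °C) is alkylated by it to the phosphonate methyl 2-(dimethoxyphosphoryl)-4-[(4aS,8aS)-2,5,5,8a-tetramethyl-3,4,4a,5,6,7,8,8a-octahydronaphthalen-1-yl]butanoate F5. Its Horner–Wadsworth–Emmons reaction with 16 (NaH, THF, 0 °C) rejoins the route at 23 after removal of the minor Z isomer.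

Step 15 (coupling–lactonisation cascade). Competing 6-endo closure to a pyranone, oxidative dimerisation of the alkyne, or erosion of alkene geometry may occur in the one-pot sequence. Fallback: setting out from 25, the acid 27 is first esterified (MeI, K2CO3, DMF) to methyl (Z)-3-iodobut-2-enoate F6. Sonogashira coupling of this ester with 25 gives the enynoate methyl (2Z,6E)-7-(hydroxymethyl)-3-methyl-9-[(4aS,8aS)-2,5,5,8a-tetramethyl-3,4,4a,5,6,7,8,8a-octahydronaphthalen-1-yl]nona-2,6-dien-4-ynoate F7, which cannot cyclise. LiOH in THF/H2O then gives 28, now isolated, and AgNO3 (10 mol %) in acetone closes the ring 5-exo-dig to come back at 29.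

**Further compounds**

F1 | step 3 | methyl 2-{[(1S,6R)-6-(2-chloropropan-2-yl)-1,3-dimethyl-2-oxocyclohex-3-en-1-yl]methyl}prop-2-enoate | CC1=CC[C@@H](C(C)(C)Cl)[C@](C)(CC(=C)C(=O)OC)C1=O
F2 | step 11 | (4aS,8aS)-1-ethenyl-2,5,5,8a-tetramethyl-3,4,4a,5,6,7,8,8a-octahydronaphthalene | C=CC1=C(C)CC[C@H]2C(C)(C)CCC[C@]12C
F3 | step 11 | 2-[(4aS,8aS)-2,5,5,8a-tetramethyl-3,4,4a,5,6,7,8,8a-octahydronaphthalen-1-yl]ethan-1-ol | OCCC1=C(C)CC[C@H]2C(C)(C)CCC[C@]12C
F4 | step 11 | (4aS,8aS)-1-(2-iodoethyl)-2,5,5,8a-tetramethyl-3,4,4a,5,6,7,8,8a-octahydronaphthalene | ICCC1=C(C)CC[C@H]2C(C)(C)CCC[C@]12C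
F5 | step 11 | methyl 2-(dimethoxyphosphoryl)-4-[(4aS,8aS)-2,5,5,8a-tetramethyl-3,4,4a,5,6,7,8,8a-octahydronaphthalen-1-yl]butanoate (epimer mixture at the phosphonate carbon) | COC(=O)C(CCC1=C(C)CC[C@H]2C(C)(C)CCC[C@]12C)P(=O)(OC)OC
F6 | step 15 | methyl (Z)-3-iodobut-2-enoate | C/C(I)=C/C(=O)OC
F7 | step 15 | methyl (2Z,6E)-7-(hydroxymethyl)-3-methyl-9-[(4aS,8aS)-2,5,5,8a-tetramethyl-3,4,4a,5,6,7,8,8a-octahydronaphthalen-1-yl]nona-2,6-dien-4-ynoate | COC(=O)/C=C(C)\C#C/C=C(/CO)CCC1=C(C)CC[C@H]2C(C)(C)CCC[C@]12C
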